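**Assumptions:** (2E,6E)-farnesol and 4-methoxy-3-methylphenol are taken as commercial. The cinchona catalyst in step 10 is used as the pseudo-enantiomer that gives the (1R,6S) epoxide.

## Retrosynthetic overview

1. Target ⇐ lipase-mediated removal of the primary acetate from a bis-acetate ⇐ epoxyquinol diol.
2. Epoxyquinol ⇐ regio- and diastereoselective 1,2-reduction of a quinone mono-epoxide ⇐ hydrolysis of an epoxy quinone monoketal.
3. Epoxide ⇐ catalytic asymmetric (chiral phase-transfer) nucleophilic epoxidation of an achiral 2-alkyl-5-methyl quinone monoketal; this sets both oxirane stereocentres.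
4. Monoketal ⇐ PhI(OAc)2/MeOH dearomatisation of 2-(12-hydroxyfarnesyl)-4-methoxy-5-methylphenol ⇐ ortho-lithiation/cuprate allylation of a MOM-protected phenol with an ω-silyloxy farnesyl bromide (from farnesol by SeO2 oxidation).
5. Ring order: the carbocycle is the starting arene and is never built; the only ring formed is the oxirane (step 10).

## Route

**Step 1**
Reactants: 1, (2E,6E)-farnesol
Product: 2, (2E,6E)-farnesyl acetate
Conditions: Ac2O, pyridine, DMAP (cat.), CH2Cl2, 0 °C → rt
Reagents that add atoms: acetic anhydride, CC(=O)OC(C)=O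
Why: Standard O-acylation masks the C1 hydroxyl and deactivates the proximal alkene for the next step.

**Step 2**
Reactants: 2, (2E,6E)-farnesyl acetate
Product: 3, (2E,6E,10E)-12-hydroxy-3,7,11-trimethyldodeca-2,6,10-trien-1-yl acetate
Conditions: SeO2 (0.5 equiv), t-BuOOH (70% aq.), salicylic acid (cat.), CH2Cl2, rt; then NaBH4, MeOH, 0 °C (returns over-oxidised enal to the alcohol)
Reagents that add atoms: tert-butyl hydroperoxide, CC(C)(C)OO (terminal oxidant; O delivered via SeO2, O=[Se]=O)
Why: Sharpless–Riley allylic oxidation (ene/[2,3]-sigmatropic) is selective for the E-methyl of the most electron-rich, remote trisubstituted alkene and gives the E-allylic alcohol.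

**Step 3**
Reactants: 3, 12-hydroxyfarnesyl acetate
Product: 4, (2E,6E,10E)-12-(tert-butyldimethylsilyloxy)-3,7,11-trimethyldodeca-2,6,10-trien-1-yl acetate
Conditions: TBSCl, imidazole, DMF, 0 °C → rt
Reagents that add atoms: TBSCl, CC(C)(C)[Si](C)(C)Cl
Why: Routine silylation of a primary alcohol; the acetate is untouched.

**Step 4**
Reactants: 4, silyloxy acetate
Product: 5, (2E,6E,10E)-12-(tert-butyldimethylsilyloxy)-3,7,11-trimethyldodeca-2,6,10-trien-1-ol
Conditions: K2CO3, MeOH, rt
Reagents that add atoms: none
Why: Mild methanolysis removes the acetate while the TBS ether is stable to carbonate.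

**Step 5**
Reactants: 5, allylic alcohol
Product: 6, (2E,6E,10E)-12-bromo-1-(tert-butyldimethylsilyloxy)-2,6,10-trimethyldodeca-2,6,10-triene (the 12-silyloxy farnesyl bromide)
Conditions: MsCl, Et3N, THF, −40 °C; then LiBr, THF, −40 → 0 °C; used crude
Reagents that add atoms: lithium bromide, [Li+].[Br-]
Why: Mesylation followed by SN2 bromide displacement under non-acidic conditions gives the primary allylic bromide without allylic transposition or E/Z erosion.

**Step 6**
Reactants: 7, 4-methoxy-3-methylphenol
Product: 8, 1-methoxy-4-(methoxymethoxy)-2-methylbenzene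
Conditions: MOMCl, i-Pr2NEt, CH2Cl2, 0 °C → rt
Reagents that add atoms: chloromethyl methyl ether, COCCl
Why: O-alkylation installs a MOM ether that protects the phenol and serves as the ortho-directing group.

**Step 7**
Reactants: 8, MOM aryl ether (2.2 equiv); 6, allylic bromide (1.0 equiv)
Product: 9, 1-(methoxymethoxy)-4-methoxy-5-methyl-2-[(2E,6E,10E)-12-(tert-butyldimethylsilyloxy)-3,7,11-trimethyldodeca-2,6,10-trien-1-yl]benzene
Conditions: n-BuLi, TMEDA, THF, 0 °C; CuBr·SMe2 (1.1 equiv), −78 → −40 °C; then 6, −78 → 0 °C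
Reagents that add atoms: none
Why: Directed ortho-metalation occurs at the unhindered C–H ortho to OMOM (the other ortho site is flanked by the methyl), and the diarylcuprate displaces the primary allylic bromide in an SN2 sense with retention of the E-alkene.

**Step 8**
Reactants: 9, protected arene
Product: 10, 2-[(2E,6E,10E)-12-hydroxy-3,7,11-trimethyldodeca-2,6,10-trien-1-yl]-4-methoxy-5-methylphenol
Conditions: HCl (1.25 M in MeOH), rt, monitored
Reagents that add atoms: none
Why: Acidic methanolysis cleaves both the aryl MOM acetal and the primary TBS ether; at rt the trisubstituted alkenes and the 2-methylallyl-type alcohol (no tertiary cation available) are stable.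

**Step 9**
Reactants: 10, p-methoxyphenol
Product: 11, 2-[(2E,6E,10E)-12-hydroxy-3,7,11-trimethyldodeca-2,6,10-trien-1-yl]-4,4-dimethoxy-5-methylcyclohexa-2,5-dien-1-one
Conditions: PhI(OAc)2 (1.1 equiv), MeOH, 0 °C, 20 min
Reagents that add atoms: methanol, CO
Why: Hypervalent-iodine oxidative dearomatisation of a p-methoxyphenol is trapped by solvent methanol at the para carbon, giving the quinone monoketal with the ketone next to the side chain.

**Step 10**
Reactants: 11, quinone monoketal
Product: 12, (1R,6S)-1-[(2E,6E,10E)-12-hydroxy-3,7,11-trimethyldodeca-2,6,10-trien-1-yl]-5,5-dimethoxy-4-methyl-7-oxabicyclo[4.1.0]hept-3-en-2-one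
Conditions: t-BuOOH (70% aq.), 2 M aq. NaOH, N-benzylcinchoninium or N-benzylcinchonidinium chloride (10 mol %; pseudo-enantiomer chosen for 1R,6S), toluene, 0 °C → rt; ee checked by chiral HPLC
Reagents that add atoms: tert-butyl hydroperoxide, CC(C)(C)OO
Why: In this Weitz–Scheffer epoxidation under chiral phase-transfer catalysis the peroxide adds only to the unsubstituted β-carbon of the chain-bearing enone (the other β-carbon carries a methyl and is neopentyl to the ketal), and the chiral ammonium ion pair selects the enone face, setting both oxirane stereocentres.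

**Step 11**
Reactants: 12, epoxy monoketal
Product: 13, (1R,6S)-1-[(2E,6E,10E)-12-hydroxy-3,7,11-trimethyldodeca-2,6,10-trien-1-yl]-4-methyl-7-oxabicyclo[4.1.0]hept-3-ene-2,5-dione
Conditions: Montmorillonite K10, wet CH2Cl2, rt
Reagents that add atoms: water, O
Why: Mild acid-clay hydrolysis of the allylic dimethyl ketal releases the second carbonyl; the electron-poor epoxy ketone and the chain alkenes tolerate these conditions.

**Step 12**
Reactants: 13, quinone mono-epoxide
Product: 14, (1R,5R,6R)-5-hydroxy-1-[(2E,6E,10E)-12-hydroxy-3,7,11-trimethyldodeca-2,6,10-trien-1-yl]-4-methyl-7-oxabicyclo[4.1.0]hept-3-en-2-one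
Conditions: DIBAL-H (2.1 equiv; 1 equiv consumed by the OH), THF, −78 °C; Rochelle salt work-up
Reagents that add atoms: none
Why: 1,2-Reduction occurs at C5=O, which is more electrophilic (no β-methyl donor) and less hindered than C2=O (flanked by the quaternary oxirane carbon whose CH2R blocks the face anti to the epoxide), and hydride adds anti to the oxirane oxygen to give the cis-epoxy alcohol (5R).

**Step 13**
Reactants: 14, epoxyquinol diol
Product: 15, (1R,2R,6R)-6-[(2E,6E,10E)-12-acetoxy-3,7,11-trimethyldodeca-2,6,10-trien-1-yl]-3-methyl-5-oxo-7-oxabicyclo[4.1.0]hept-3-en-2-yl acetate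
Conditions: Ac2O (3 equiv), pyridine, DMAP (5 mol %), CH2Cl2, 0 °C
Reagents that add atoms: acetic anhydride, CC(=O)OC(C)=O
Why: Exhaustive acylation esterifies both hydroxyls with retention at the ring carbinol; the epoxy enone is stable to these mildly basic conditions.

**Step 14**
Reactants: 15, bis-acetate
Product: 16, yanuthone L, (1R,2R,6R)-6-[(2E,6E,10E)-12-hydroxy-3,7,11-trimethyldodeca-2,6,10-trien-1-yl]-3-methyl-5-oxo-7-oxabicyclo[4.1.0]hept-3-en-2-yl acetate
Conditions: lipase (immobilised Candida antarctica lipase B, Novozym 435), n-BuOH (5 equiv), MTBE, 30 °C; stopped at complete mono-deacetylation (HPLC)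
Reagents that add atoms: none
Why: Lipase-catalysed regioselective transesterification removes only the unhindered primary allylic acetate, because the ring secondary acetate flanked by the C-methyl and the oxirane is not accepted by the active site; the neutral conditions leave the epoxy enone and all stereocentres untouched.

## Compound list

1 | (2E,6E)-farnesol | OC/C=C(\C)CC/C=C(\C)CCC=C(C)C | starting material
2 | (2E,6E)-farnesyl acetate | CC(=O)OC/C=C(\C)CC/C=C(\C)CCC=C(C)C | intermediate
3 | (2E,6E,10E)-12-hydroxy-3,7,11-trimethyldodeca-2,6,10-trien-1-yl acetate | CC(=O)OC/C=C(\C)CC/C=C(\C)CC/C=C(\C)CO | intermediate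
4 | (2E,6E,10E)-12-(TBS-oxy)-3,7,11-trimethyldodeca-2,6,10-trien-1-yl acetate | CC(=O)OC/C=C(\C)CC/C=C(\C)CC/C=C(\C)CO[Si](C)(C)C(C)(C)C | intermediate
5 | (2E,6E,10E)-12-(TBS-oxy)-3,7,11-trimethyldodeca-2,6,10-trien-1-ol | OC/C=C(\C)CC/C=C(\C)CC/C=C(\C)CO[Si](C)(C)C(C)(C)C | intermediate
6 | (2E,6E,10E)-12-bromo-1-(TBS-oxy)-2,6,10-trimethyldodeca-2,6,10-triene | BrC/C=C(\C)CC/C=C(\C)CC/C=C(\C)CO[Si](C)(C)C(C)(C)C | intermediate
7 | 4-methoxy-3-methylphenol | COc1ccc(O)cc1C | starting material
8 | 1-methoxy-4-(methoxymethoxy)-2-methylbenzene | COCOc1ccc(OC)c(C)c1 | intermediate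
9 | 1-(methoxymethoxy)-4-methoxy-5-methyl-2-[(2E,6E,10E)-12-(TBS-oxy)-3,7,11-trimethyldodeca-2,6,10-trienyl]benzene | COCOc1cc(C)c(OC)cc1C/C=C(\C)CC/C=C(\C)CC/C=C(\C)CO[Si](C)(C)C(C)(C)C | intermediate
10 | 2-[(2E,6E,10E)-12-hydroxy-3,7,11-trimethyldodeca-2,6,10-trienyl]-4-methoxy-5-methylphenol | Oc1cc(C)c(OC)cc1C/C=C(\C)CC/C=C(\C)CC/C=C(\C)CO | intermediate
11 | 2-[(2E,6E,10E)-12-hydroxy-3,7,11-trimethyldodeca-2,6,10-trienyl]-4,4-dimethoxy-5-methylcyclohexa-2,5-dien-1-one | O=C1C=C(C)C(OC)(OC)C=C1C/C=C(\C)CC/C=C(\C)CC/C=C(\C)CO | intermediate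
12 | (1R,6S)-1-[(2E,6E,10E)-12-hydroxy-3,7,11-trimethyldodeca-2,6,10-trienyl]-5,5-dimethoxy-4-methyl-7-oxabicyclo[4.1.0]hept-3-en-2-one | COC1(OC)C(C)=CC(=O)[C@]2(C/C=C(\C)CC/C=C(\C)CC/C=C(\C)CO)O[C@H]12 | intermediate
13 | (1R,6S)-1-[(2E,6E,10E)-12-hydroxy-3,7,11-trimethyldodeca-2,6,10-trienyl]-4-methyl-7-oxabicyclo[4.1.0]hept-3-ene-2,5-dione | O=C1C(C)=CC(=O)[C@]2(C/C=C(\C)CC/C=C(\C)CC/C=C(\C)CO)O[C@H]12 | intermediate
14 | (1R,5R,6R)-5-hydroxy-1-[(2E,6E,10E)-12-hydroxy-3,7,11-trimethyldodeca-2,6,10-trienyl]-4-methyl-7-oxabicyclo[4.1.0]hept-3-en-2-one | O[C@@H]1C(C)=CC(=O)[C@]2(C/C=C(\C)CC/C=C(\C)CC/C=C(\C)CO)O[C@H]12 | intermediate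
15 | (1R,2R,6R)-6-[(2E,6E,10E)-12-acetoxy-3,7,11-trimethyldodeca-2,6,10-trienyl]-3-methyl-5-oxo-7-oxabicyclo[4.1.0]hept-3-en-2-yl acetate | CC(=O)O[C@@H]1C(C)=CC(=O)[C@]2(C/C=C(\C)CC/C=C(\C)CC/C=C(\C)COC(C)=O)O[C@H]12 | intermediate
16 | yanuthone L | CC(=O)O[C@@H]1C(C)=CC(=O)[C@]2(C/C=C(\C)CC/C=C(\C)CC/C=C(\C)CO)O[C@H]12 | target

## Summary

Total steps: 14. Longest linear sequence: 13 (farnesol → 1–5, then 7–14); the arene branch contributes one step (6) before the convergent coupling.

Three steps most likely to fail, with fallbacks: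

1. **Step 10 (asymmetric phase-transfer epoxidation; ee and rate on an α-alkyl dienone are not guaranteed).** Fallback: epoxidise racemically (TBHP/DBU), carry the material to (±)-14, and obtain the single enantiomer by lipase-catalysed kinetic resolution (enantioselective acetylation of the ring carbinol with vinyl acetate). Stereocontrol then moves from the epoxidation to an enzymatic resolution.

2. **Step 12 (regio- and stereoselective mono-reduction of the ene-dione; risk of C2=O reduction or over-reduction).** Fallback: remove the regiochemical question by masking. Keep the chain OH as a TBDPS ether, Luche-reduce the C2 ketone of 12 while C5 is still the ketal, protect that alcohol as a TES ether, hydrolyse the ketal, Luche-reduce the now unique C5 ketone (anti to the epoxide), acetylate, remove TES, re-oxidise C2–OH with Dess–Martin periodinane, then desilylate.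

3. **Step 7 (ortho-lithiation/cuprate allylation; risk of SN2′ product, lateral lithiation, or E/Z erosion).** Fallback: change the C–C bond-forming manifold. Trap the same aryllithium with B(OMe)3 and join the arylboronic acid to bromide 6 by Pd(0)-catalysed sp2–sp3 Suzuki coupling, which gives the linear E-allyl arene. Alternatively, obtain the aryl metal by Br/Li exchange from 2-bromo-4-methoxy-5-methylphenol MOM ether to fix the position unambiguously.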